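**Retrosynthetic overview**

1. The C8 ester (Steglich acylation) and the silyl groups on O10 and O15 are adjusted last; the whole bicyclic core comes from one operation.
2. Key disconnection C6–C7: chromium-mediated intramolecular allylation of the C6 aldehyde by the 2-(bromomethyl)enoate C13–C11(C12)=C7. The ten-membered carbocycle (C1–C10) closes first; the C6 alkoxide then closes the five-membered lactone (O–C6–C7–C11–C12) in the same flask, creating C6, C7 and the C11=C13 methylene.
3. Enabling feature: C7 is the γ-carbon of a 2-carboxyallyl unit (C13–C11(C12)=C7) and C6 is a carbinol carbon γ to C12. The C3 ketone / Z-C4=C5 / C6 aldehyde array is the ring-opened form of a 2,3-disubstituted furan (temporary ring O–C3–C4–C5–C6), so the cis turn needed for ten-ring closure is built in.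
4. Acyclic precursor: the furan (from 3-furoic acid) is joined at C2 by a Heck reaction to the vinyl group of (R)-linalool (C10 from the chiral pool); C8–O comes from proline α-aminoxylation; C11–C13 from a Morita–Baylis–Hillman reaction and SN2' bromination.
5. Ring order: furan (temporary, opened by singlet oxygen) → ten-membered carbocycle → γ-lactone.

Key step: step 15

Remark on the chemistry: germacranolide numbering is used (ring C1–C10, lactone carbons C11–C13, C14 = methyl on C10, C15 = CH2O on C4). (R)-Linalool and (R)-2-methylbutanoic acid, the enantiomer the given structure requires, are taken as commercial in high enantiomeric purity.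

**Route**

Step 1
Reactants: 1 furan-3-carboxylic acid
Product: 3 2-iodofuran-3-carboxylic acid, via dilithiated furoate 2 (not isolated)
Conditions: lithium diisopropylamide (2.2 equiv), THF, −78 °C; then I2, THF, −78 °C; aq. HCl
Reagents that add atoms: iodine, [I][I]
Why: the carboxylate directs the amide base to the adjacent C2–H (directed ortho-metalation of the 3-furoate dianion) and the C2–lithium is trapped by iodine, which places the halogen regiospecifically next to the future C15 carbon.

Step 2
Reactants: 3 2-iodofuran-3-carboxylic acid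
Product: 4 (2-iodofuran-3-yl)methanol
Conditions: BH3·SMe2, THF, 0 °C to rt; MeOH quench
Reagents that add atoms: none
Why: borane reduces the carboxylic acid chemoselectively to the primary alcohol (acyloxyborane pathway) without touching the furyl iodide.

Step 3
Reactants: 4 (2-iodofuran-3-yl)methanol
Product: 5 tert-butyl[(2-iodofuran-3-yl)methoxy]diphenylsilane
Conditions: TBDPSCl, imidazole, DMF, 0 °C to rt
Reagents that add atoms: tert-butyl(chloro)diphenylsilane, CC(C)(C)[Si](Cl)(c1ccccc1)c1ccccc1
Why: standard imidazole-promoted silylation gives a primary TBDPS ether that should survive every later step and is removed only at the end.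

Step 4
Reactants: 6 (R)-linalool
Product: 7 triethyl{[(3R)-3,7-dimethylocta-1,6-dien-3-yl]oxy}silane
Conditions: TESOTf, 2,6-lutidine, CH2Cl2, −78 to 0 °C
Reagents that add atoms: triethylsilyl trifluoromethanesulfonate, CC[Si](CC)(CC)OS(=O)(=O)C(F)(F)F
Why: a silyl triflate with a hindered base silylates the tertiary allylic alcohol without ionisation (O-silylation), so the chiral-pool C10 centre is carried over unchanged and lactol formation of the aldehyde made in step 5 is prevented.

Step 5
Reactants: 7 triethyl{[(3R)-3,7-dimethylocta-1,6-dien-3-yl]oxy}silane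
Product: 9 (4R)-4-methyl-4-(triethylsilyloxy)hex-5-enal, via secondary ozonide 8 (not isolated)
Conditions: O3 (1.0 equiv), CH2Cl2, −78 °C, stopped when 7 is consumed; then PPh3, −78 °C to rt
Reagents that add atoms: ozone, [O-][O+]=O
Why: Criegee ozonolysis with reductive work-up should be selective for the electron-rich trisubstituted (prenyl) alkene over the monosubstituted vinyl group, which sits on a quaternary, inductively deactivated carbon.

Step 6
Reactants: 9 (4R)-4-methyl-4-(triethylsilyloxy)hex-5-enal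
Product: 11 (2R,4R)-2-(anilinooxy)-4-methyl-4-(triethylsilyloxy)hex-5-en-1-ol, via α-anilinooxy aldehyde 10 (not isolated)
Conditions: PhNO (1.0 equiv), L-proline (20 mol %), CHCl3, 4 °C; then NaBH4, EtOH, 0 °C
Reagents that add atoms: nitrosobenzene, O=Nc1ccccc1
Why: proline enamine catalysis (α-aminoxylation) delivers the nitroso oxygen to one enamine face through the carboxylic acid hydrogen bond, L-proline giving the 2R centre (future C8) under catalyst control regardless of the remote C10 centre, and immediate borohydride reduction prevents epimerisation.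

Step 7
Reactants: 11 (2R,4R)-2-(anilinooxy)-4-methyl-4-(triethylsilyloxy)hex-5-en-1-ol
Product: 12 (2R,4R)-4-methyl-4-(triethylsilyloxy)hex-5-ene-1,2-diol
Conditions: Zn dust, AcOH/THF 1:4, 0 °C to rt
Reagents that add atoms: none
Why: zinc in acetic acid cleaves the weak N–O bond reductively (dissolving-metal reduction) without touching the alkene or the tertiary silyl ether, and the C8 configuration is not involved.

Step 8
Reactants: 12 (2R,4R)-4-methyl-4-(triethylsilyloxy)hex-5-ene-1,2-diol
Product: 13 (2R,4R)-4-methyl-1,2,4-tris(triethylsilyloxy)hex-5-ene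
Conditions: TESCl (2.5 equiv), imidazole, DMF, 0 °C to rt
Reagents that add atoms: chlorotriethylsilane, CC[Si](Cl)(CC)CC
Why: exhaustive imidazole-promoted silylation of the primary and secondary hydroxyls sets up their differentiation in step 9.

Step 9
Reactants: 13 (2R,4R)-4-methyl-1,2,4-tris(triethylsilyloxy)hex-5-ene
Product: 14 (2R,4R)-4-methyl-2,4-bis(triethylsilyloxy)hex-5-en-1-ol
Conditions: PPTS (0.1 equiv), MeOH/CH2Cl2 1:4, −10 °C, stopped at consumption of 13
Reagents that add atoms: none
Why: acid-catalysed methanolysis of silyl ethers is strongly sterically graded (primary faster than secondary faster than tertiary), so the primary TES ether should be released selectively at low temperature.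

Step 10
Reactants: 14 (2R,4R)-4-methyl-2,4-bis(triethylsilyloxy)hex-5-en-1-ol; 5 tert-butyl[(2-iodofuran-3-yl)methoxy]diphenylsilane
Product: 15 (2R,4R,5E)-6-{3-[(tert-butyldiphenylsilyloxy)methyl]furan-2-yl}-4-methyl-2,4-bis(triethylsilyloxy)hex-5-en-1-ol
Conditions: Pd(OAc)2 (5 mol %), n-Bu4NCl, NaHCO3, DMF, 50 °C, dark
Reagents that add atoms: none
Why: Mizoroki–Heck reaction under ligand-free Jeffery conditions, in which the furyl–palladium species adds to the terminal alkene carbon and syn β-hydride elimination can only occur away from the quaternary C10, giving the E-alkene C1=C2 conjugated to the furan.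

Step 11
Reactants: 15 (2R,4R,5E)-6-{3-[(tert-butyldiphenylsilyloxy)methyl]furan-2-yl}-4-methyl-2,4-bis(triethylsilyloxy)hex-5-en-1-ol
Product: 16 (2R,4R,5E)-6-{3-[(tert-butyldiphenylsilyloxy)methyl]furan-2-yl}-4-methyl-2,4-bis(triethylsilyloxy)hex-5-enal
Conditions: Dess–Martin periodinane, NaHCO3, CH2Cl2, 0 °C
Reagents that add atoms: none
Why: Dess–Martin oxidation under bicarbonate buffer gives the α-silyloxy aldehyde without acid that could ionise the furyl-conjugated tertiary allylic ether or epimerise C8.

Step 12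
Reactants: 16 (2R,4R,5E)-6-{3-[(tert-butyldiphenylsilyloxy)methyl]furan-2-yl}-4-methyl-2,4-bis(triethylsilyloxy)hex-5-enal
Product: 17 methyl (4R,6R,7E)-8-{3-[(tert-butyldiphenylsilyloxy)methyl]furan-2-yl}-3-hydroxy-6-methyl-2-methylidene-4,6-bis(triethylsilyloxy)oct-7-enoate (both C3 epimers)
Conditions: methyl acrylate (10 equiv), DABCO (1 equiv), MeOH (2 equiv), rt, dark
Reagents that add atoms: methyl acrylate, C=CC(=O)OC
Why: Morita–Baylis–Hillman reaction, in which the DABCO–acrylate zwitterion adds to the aldehyde and attaches C11 to C7; the new carbinol centre is formed as an inconsequential epimer mixture because it becomes sp2 in step 13.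

Step 13
Reactants: 17 methyl (4R,6R,7E)-8-{3-[(tert-butyldiphenylsilyloxy)methyl]furan-2-yl}-3-hydroxy-6-methyl-2-methylidene-4,6-bis(triethylsilyloxy)oct-7-enoate
Product: 19 methyl (2Z,4R,6R,7E)-2-(bromomethyl)-8-{3-[(tert-butyldiphenylsilyloxy)methyl]furan-2-yl}-6-methyl-4,6-bis(triethylsilyloxy)octa-2,7-dienoate, via allylic mesylate 18 (not isolated)
Conditions: MsCl, Et3N, CH2Cl2, −30 °C; then LiBr (5 equiv), THF, 0 °C to rt
Reagents that add atoms: lithium bromide, [Li+].[Br-]
Why: mesylation followed by bromide SN2' displacement (allylic transposition) moves the double bond to C7=C11 and places bromine on C13, the Z-isomer (C8 cis to CH2Br) being expected as is general for Baylis–Hillman-derived bromides, and no acid or electrophilic bromine touches the furan.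

Step 14
Reactants: 19 methyl (2Z,4R,6R,7E)-2-(bromomethyl)-8-{3-[(tert-butyldiphenylsilyloxy)methyl]furan-2-yl}-6-methyl-4,6-bis(triethylsilyloxy)octa-2,7-dienoate
Product: 21 methyl (2Z,4R,6R,7E,10Z)-2-(bromomethyl)-10-[(tert-butyldiphenylsilyloxy)methyl]-6-methyl-9,12-dioxo-4,6-bis(triethylsilyloxy)dodeca-2,7,10-trienoate, via furan endoperoxide 20 (not isolated)
Conditions: O2, tetraphenylporphyrin (1 mol %), visible light, CH2Cl2, −78 °C; then Me2S, −78 to −20 °C; used at once, dark
Reagents that add atoms: oxygen, O=O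
Why: singlet oxygen adds across the 2,5-positions of the furan ([4+2] cycloaddition) much faster than it reacts with the other alkenes, and reduction of the endoperoxide with Me2S unveils the C3 ketone, the C6 aldehyde and the C4=C5 double bond, whose Z-geometry is inherited from the ring.

Step 15
Reactants: 21 methyl (2Z,4R,6R,7E,10Z)-2-(bromomethyl)-10-[(tert-butyldiphenylsilyloxy)methyl]-6-methyl-9,12-dioxo-4,6-bis(triethylsilyloxy)dodeca-2,7,10-trienoate
Product: 24 (1E,4Z,6R,7S,8R,10R)-15-(tert-butyldiphenylsilyloxy)-3-oxo-8,10-bis(triethylsilyloxy)germacra-1,4,11(13)-trien-12,6-olide, via allylchromium dichloride 22 (not isolated), via chromium alkoxide ester 23 (not isolated)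
Conditions: CrCl2 (10 equiv), THF/DMF 4:1, 25 °C, 21 added by syringe pump over 10 h (final 2 mM), dark, argon; then 40 °C, 2 h; aq. NH4Cl
Reagents that add atoms: none
Why: Halogen abstraction by two CrCl2 converts the 2-(bromomethyl)enoate into a 2-(methoxycarbonyl)allyl chromium dichloride (trivalent chromium) that equilibrates by 1,3-metal shift and adds through its γ-carbon C7 to the chromium-bound aldehyde C6 in a six-membered chair (Nozaki–Hiyama–Kishi/Barbier allylation), transposing the double bond to C11=C13, after which the trivalent chromium alkoxide on O6 acylates on the neighbouring methyl ester. The closest known reaction type is the chromium-mediated intramolecular allylation of ω-formyl 2-(bromomethyl)alk-2-enoates that delivers ten-membered germacranolide lactones. The carbocycle closes in a 10-exo-trig mode (carbonyl oxygen outside the ring, the turn supplied by the Z-C4=C5 bond held over from the furan) and the lactone in a 5-exo-trig acyl substitution (O6 onto C12). C6 and C7 are set together: the chair with C5 and C8 both pseudo-equatorial gives the anti adduct and hence the 6,7-trans lactone, while the C8 stereocentre fixes the face of C7, because A(1,3) strain with the C11 substituent should keep H8 in the allyl plane, the ring tether C9 must then lie anti to the forming bond (the gauche position next to C5 would impose a syn-pentane contact inside the forming ring) and the silyloxy group points outside, which corresponds to the target configuration at C6 and C7 (written 7S in 24 only because the O-silyl branch changes the priority order). The step needs aldehyde-over-ketone selectivity (inherent to allylchromium reagents, and 1,2-attack on the C3 ketone would require an E-alkene in a seven-membered ring), intramolecular over intermolecular reaction (slow addition at 2 mM) and no 1,4-elimination across C13–C8, which the poor silanolate leaving group on C8 should secure.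

Step 16
Reactants: 24 (1E,4Z,6R,7S,8R,10R)-15-(tert-butyldiphenylsilyloxy)-3-oxo-8,10-bis(triethylsilyloxy)germacra-1,4,11(13)-trien-12,6-olide
Product: 25 (1E,4Z,6R,7R,8R,10R)-15-(tert-butyldiphenylsilyloxy)-8-hydroxy-3-oxo-10-(triethylsilyloxy)germacra-1,4,11(13)-trien-12,6-olide
Conditions: PPTS (0.3 equiv), MeOH/CH2Cl2 1:1, 0 °C to rt, dark
Reagents that add atoms: none
Why: acid-catalysed methanolysis should remove the secondary C8 TES ether faster than the tertiary C10 TES ether and leave the TBDPS ether (steric grading of silyl ether solvolysis), and the non-basic medium avoids migration of the lactone to O8.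

Step 17
Reactants: 25 (1E,4Z,6R,7R,8R,10R)-15-(tert-butyldiphenylsilyloxy)-8-hydroxy-3-oxo-10-(triethylsilyloxy)germacra-1,4,11(13)-trien-12,6-olide; 26 (R)-2-methylbutanoic acid
Product: 27 (1E,4Z,6R,7R,8R,10R)-15-(tert-butyldiphenylsilyloxy)-8-[(2R)-2-methylbutanoyloxy]-3-oxo-10-(triethylsilyloxy)germacra-1,4,11(13)-trien-12,6-olide
Conditions: 26 (3 equiv), N,N'-diisopropylcarbodiimide (3 equiv), DMAP (0.3 equiv), CH2Cl2, 0 °C to rt, dark
Reagents that add atoms: none
Why: Steglich esterification acylates the only free hydroxyl with retention at C8 and, at 0 °C, should not epimerise the α-centre of the acid.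

Step 18
Reactants: 27 (1E,4Z,6R,7R,8R,10R)-15-(tert-butyldiphenylsilyloxy)-8-[(2R)-2-methylbutanoyloxy]-3-oxo-10-(triethylsilyloxy)germacra-1,4,11(13)-trien-12,6-olide
Product: 28 (1E,4Z,6R,7R,8R,10R)-10,15-dihydroxy-8-[(2R)-2-methylbutanoyloxy]-3-oxogermacra-1,4,11(13)-trien-12,6-olide (CNP0232405.1)
Conditions: HF·pyridine, pyridine, THF, 0 °C to rt, polypropylene vessel, dark
Reagents that add atoms: none
Why: buffered fluoride-mediated desilylation should cleave the tertiary TES and primary TBDPS ethers while the dienone, the α-methylene lactone and the ester, all base-sensitive, are left intact.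

**Compound list**

1 | furan-3-carboxylic acid | OC(=O)c1ccoc1 | starting material
2 | lithium 2-lithiofuran-3-carboxylate (not isolated) | [Li]OC(=O)c1ccoc1[Li] | intermediate
3 | 2-iodofuran-3-carboxylic acid | OC(=O)c1ccoc1I | intermediate
4 | (2-iodofuran-3-yl)methanol | OCc1ccoc1I | intermediate
5 | tert-butyl[(2-iodofuran-3-yl)methoxy]diphenylsilane | CC(C)(C)[Si](OCc1ccoc1I)(c1ccccc1)c1ccccc1 | intermediate
6 | (R)-linalool, (3R)-3,7-dimethylocta-1,6-dien-3-ol | C=C[C@](C)(O)CCC=C(C)C | starting material
7 | triethyl{[(3R)-3,7-dimethylocta-1,6-dien-3-yl]oxy}silane | C=C[C@](C)(O[Si](CC)(CC)CC)CCC=C(C)C | intermediate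
8 | 3,3-dimethyl-5-[(3R)-3-methyl-3-(triethylsilyloxy)pent-4-enyl]-1,2,4-trioxolane (not isolated) | C=C[C@](C)(O[Si](CC)(CC)CC)CCC1OOC(C)(C)O1 | intermediate
9 | (4R)-4-methyl-4-(triethylsilyloxy)hex-5-enal | C=C[C@](C)(O[Si](CC)(CC)CC)CCC=O | intermediate
10 | (2R,4R)-2-(anilinooxy)-4-methyl-4-(triethylsilyloxy)hex-5-enal (not isolated) | C=C[C@](C)(O[Si](CC)(CC)CC)C[C@@H](ONc1ccccc1)C=O | intermediate
11 | (2R,4R)-2-(anilinooxy)-4-methyl-4-(triethylsilyloxy)hex-5-en-1-ol | C=C[C@](C)(O[Si](CC)(CC)CC)C[C@@H](ONc1ccccc1)CO | intermediate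
12 | (2R,4R)-4-methyl-4-(triethylsilyloxy)hex-5-ene-1,2-diol | C=C[C@](C)(O[Si](CC)(CC)CC)C[C@@H](O)CO | intermediate
13 | (2R,4R)-4-methyl-1,2,4-tris(triethylsilyloxy)hex-5-ene | C=C[C@](C)(O[Si](CC)(CC)CC)C[C@@H](O[Si](CC)(CC)CC)CO[Si](CC)(CC)CC | intermediate
14 | (2R,4R)-4-methyl-2,4-bis(triethylsilyloxy)hex-5-en-1-ol | C=C[C@](C)(O[Si](CC)(CC)CC)C[C@@H](O[Si](CC)(CC)CC)CO | intermediate
15 | (2R,4R,5E)-6-{3-[(tert-butyldiphenylsilyloxy)methyl]furan-2-yl}-4-methyl-2,4-bis(triethylsilyloxy)hex-5-en-1-ol | CC(C)(C)[Si](OCc1ccoc1/C=C/[C@](C)(O[Si](CC)(CC)CC)C[C@@H](O[Si](CC)(CC)CC)CO)(c1ccccc1)c1ccccc1 | intermediate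
16 | (2R,4R,5E)-6-{3-[(tert-butyldiphenylsilyloxy)methyl]furan-2-yl}-4-methyl-2,4-bis(triethylsilyloxy)hex-5-enal | CC(C)(C)[Si](OCc1ccoc1/C=C/[C@](C)(O[Si](CC)(CC)CC)C[C@@H](O[Si](CC)(CC)CC)C=O)(c1ccccc1)c1ccccc1 | intermediate
17 | methyl (4R,6R,7E)-8-{3-[(tert-butyldiphenylsilyloxy)methyl]furan-2-yl}-3-hydroxy-6-methyl-2-methylidene-4,6-bis(triethylsilyloxy)oct-7-enoate (C3 epimers) | CC(C)(C)[Si](OCc1ccoc1/C=C/[C@](C)(O[Si](CC)(CC)CC)C[C@@H](O[Si](CC)(CC)CC)C(O)C(=C)C(=O)OC)(c1ccccc1)c1ccccc1 | intermediate
18 | 3-O-methanesulfonate of 17 (not isolated) | CC(C)(C)[Si](OCc1ccoc1/C=C/[C@](C)(O[Si](CC)(CC)CC)C[C@@H](O[Si](CC)(CC)CC)C(OS(C)(=O)=O)C(=C)C(=O)OC)(c1ccccc1)c1ccccc1 | intermediate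
19 | methyl (2Z,4R,6R,7E)-2-(bromomethyl)-8-{3-[(tert-butyldiphenylsilyloxy)methyl]furan-2-yl}-6-methyl-4,6-bis(triethylsilyloxy)octa-2,7-dienoate | CC(C)(C)[Si](OCc1ccoc1/C=C/[C@](C)(O[Si](CC)(CC)CC)C[C@@H](O[Si](CC)(CC)CC)/C=C(\CBr)C(=O)OC)(c1ccccc1)c1ccccc1 | intermediate
20 | 2,5-endoperoxide of the furan of 19 (2,3,7-trioxabicyclo[2.2.1]hept-5-ene, bridgehead epimers, not isolated) | CC(C)(C)[Si](OCC1=CC2OOC1(/C=C/[C@](C)(O[Si](CC)(CC)CC)C[C@@H](O[Si](CC)(CC)CC)/C=C(\CBr)C(=O)OC)O2)(c1ccccc1)c1ccccc1 | intermediate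
21 | methyl (2Z,4R,6R,7E,10Z)-2-(bromomethyl)-10-[(tert-butyldiphenylsilyloxy)methyl]-6-methyl-9,12-dioxo-4,6-bis(triethylsilyloxy)dodeca-2,7,10-trienoate | O=C/C=C(/CO[Si](c1ccccc1)(c1ccccc1)C(C)(C)C)C(=O)/C=C/[C@](C)(O[Si](CC)(CC)CC)C[C@@H](O[Si](CC)(CC)CC)/C=C(\CBr)C(=O)OC | intermediate
22 | allylchromium dichloride derived from 21 (CrCl2 in place of Br on C13, not isolated) | O=C/C=C(/CO[Si](c1ccccc1)(c1ccccc1)C(C)(C)C)C(=O)/C=C/[C@](C)(O[Si](CC)(CC)CC)C[C@@H](O[Si](CC)(CC)CC)/C=C(\C[Cr](Cl)Cl)C(=O)OC | intermediate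
23 | ring-closed methyl ester with the chromium alkoxide on O6: ten-membered carbocycle carrying the 2-(methoxycarbonyl)vinyl group on C7, configuration at C6, C7, C8 and C10 as in 24 (not isolated) | C=C(C(=O)OC)[C@H]1[C@H](O[Cr](Cl)Cl)/C=C(/CO[Si](c2ccccc2)(c2ccccc2)C(C)(C)C)C(=O)/C=C/[C@](C)(O[Si](CC)(CC)CC)C[C@H]1O[Si](CC)(CC)CC | intermediate
24 | (1E,4Z,6R,7S,8R,10R)-15-(tert-butyldiphenylsilyloxy)-3-oxo-8,10-bis(triethylsilyloxy)germacra-1,4,11(13)-trien-12,6-olide (6,7-trans lactone, geometry as in the target) | C=C1C(=O)O[C@@H]2/C=C(/CO[Si](c3ccccc3)(c3ccccc3)C(C)(C)C)C(=O)/C=C/[C@](C)(O[Si](CC)(CC)CC)C[C@@H](O[Si](CC)(CC)CC)[C@@H]12 | intermediate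
25 | (1E,4Z,6R,7R,8R,10R)-15-(tert-butyldiphenylsilyloxy)-8-hydroxy-3-oxo-10-(triethylsilyloxy)germacra-1,4,11(13)-trien-12,6-olide | C=C1C(=O)O[C@@H]2/C=C(/CO[Si](c3ccccc3)(c3ccccc3)C(C)(C)C)C(=O)/C=C/[C@](C)(O[Si](CC)(CC)CC)C[C@@H](O)[C@@H]12 | intermediate
26 | (R)-2-methylbutanoic acid | CC[C@@H](C)C(=O)O | starting material
27 | (1E,4Z,6R,7R,8R,10R)-15-(tert-butyldiphenylsilyloxy)-8-[(2R)-2-methylbutanoyloxy]-3-oxo-10-(triethylsilyloxy)germacra-1,4,11(13)-trien-12,6-olide | C=C1C(=O)O[C@@H]2/C=C(/CO[Si](c3ccccc3)(c3ccccc3)C(C)(C)C)C(=O)/C=C/[C@](C)(O[Si](CC)(CC)CC)C[C@@H](OC(=O)[C@H](C)CC)[C@@H]12 | intermediate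
28 | (1E,4Z,6R,7R,8R,10R)-10,15-dihydroxy-8-[(2R)-2-methylbutanoyloxy]-3-oxogermacra-1,4,11(13)-trien-12,6-olide | C=C1C(=O)O[C@@H]2/C=C(/CO)C(=O)/C=C/[C@](C)(O)C[C@@H](OC(=O)[C@H](C)CC)[C@@H]12 | target

**Step count and risks**

Total step count: 18. Longest linear sequence: 15 steps (steps 4 to 18, from (R)-linalool); the furan branch (steps 1 to 3) joins in step 10.

Steps most likely to fail:

1. Step 15. What may go wrong: single-electron reduction or oligomerisation of the enedione-aldehyde by the excess divalent chromium before ring closure, and erosion of facial control at C7 if the silyloxy group instead of H8 takes the inside position in the transition state. The fallback is a polar, non-reductive closure that sets out from 17 and returns at 24. Acetylation (Ac2O, DMAP, pyridine) should give the allylic acetate F1. SN2' substitution with Bu3SnLi and CuBr·SMe2 (THF, −78 °C) should give the 2-(stannylmethyl)enoate F2. Singlet oxygen followed by Me2S, as in step 14, should pass through the furan endoperoxide F3 to the keto-aldehyde stannane F4. BF3·OEt2 (CH2Cl2, −78 °C, high dilution) should then close the ten-membered ring by intramolecular allylstannane addition to the aldehyde, giving the hydroxy ester F5, which is lactonised with PPTS to rejoin the route at 24.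

2. Step 14. What may go wrong: cycloaddition of singlet oxygen across the vinylfuran diene instead of the furan 2,5-positions, over-oxidation, and Z to E isomerisation of the cis-enedione during handling. The fallback sets out from 19 and returns at 21. Oxidation with NBS and NaHCO3 in MeOH at −40 °C (Clauson-Kaas type) should give the 2,5-dimethoxy-2,5-dihydrofuran F6, a storable masked enedione, which is hydrolysed with PPTS in wet acetone at 0 °C immediately before the ring closure.

3. Step 12. What may go wrong: slow conversion of the hindered α-silyloxy aldehyde, which allows base-mediated epimerisation at C8 and degradation of the aldehyde over the long reaction time. The fallback sets out from 16 and returns at 17 with no new isolated compound: hydroalumination of methyl propiolate with i-Bu2AlH and N-methylmorpholine N-oxide (THF, 0 °C) gives the α-(methoxycarbonyl)vinylalane, which adds to 16 within hours under non-basic conditions (vinylalumination) to give the same adduct.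

**Further compounds**

F1 | step 15 | methyl (4R,6R,7E)-3-acetoxy-8-{3-[(tert-butyldiphenylsilyloxy)methyl]furan-2-yl}-6-methyl-2-methylidene-4,6-bis(triethylsilyloxy)oct-7-enoate (C3 epimers) | CC(C)(C)[Si](OCc1ccoc1/C=C/[C@](C)(O[Si](CC)(CC)CC)C[C@@H](O[Si](CC)(CC)CC)C(OC(C)=O)C(=C)C(=O)OC)(c1ccccc1)c1ccccc1
F2 | step 15 | methyl (2Z,4R,6R,7E)-8-{3-[(tert-butyldiphenylsilyloxy)methyl]furan-2-yl}-6-methyl-4,6-bis(triethylsilyloxy)-2-[(tributylstannyl)methyl]octa-2,7-dienoate | CC(C)(C)[Si](OCc1ccoc1/C=C/[C@](C)(O[Si](CC)(CC)CC)C[C@@H](O[Si](CC)(CC)CC)/C=C(\C[Sn](CCCC)(CCCC)CCCC)C(=O)OC)(c1ccccc1)c1ccccc1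
F3 | step 15 | 2,5-endoperoxide of the furan of F2 (bridgehead epimers, not isolated) | CC(C)(C)[Si](OCC1=CC2OOC1(/C=C/[C@](C)(O[Si](CC)(CC)CC)C[C@@H](O[Si](CC)(CC)CC)/C=C(\C[Sn](CCCC)(CCCC)CCCC)C(=O)OC)O2)(c1ccccc1)c1ccccc1
F4 | step 15 | methyl (2Z,4R,6R,7E,10Z)-10-[(tert-butyldiphenylsilyloxy)methyl]-6-methyl-9,12-dioxo-4,6-bis(triethylsilyloxy)-2-[(tributylstannyl)methyl]dodeca-2,7,10-trienoate | O=C/C=C(/CO[Si](c1ccccc1)(c1ccccc1)C(C)(C)C)C(=O)/C=C/[C@](C)(O[Si](CC)(CC)CC)C[C@@H](O[Si](CC)(CC)CC)/C=C(\C[Sn](CCCC)(CCCC)CCCC)C(=O)OC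
F5 | step 15 | ring-closed hydroxy ester: ten-membered carbocycle with free 6-hydroxyl and the 2-(methoxycarbonyl)vinyl group on C7, configuration as in 24 | C=C(C(=O)OC)[C@H]1[C@H](O)/C=C(/CO[Si](c2ccccc2)(c2ccccc2)C(C)(C)C)C(=O)/C=C/[C@](C)(O[Si](CC)(CC)CC)C[C@H]1O[Si](CC)(CC)CC
F6 | step 14 | 2,5-dimethoxy-2,5-dihydrofuran derived from the furan of 19 (acetal epimers) | CC(C)(C)[Si](OCC1=CC(OC)OC1(OC)/C=C/[C@](C)(O[Si](CC)(CC)CC)C[C@@H](O[Si](CC)(CC)CC)/C=C(\CBr)C(=O)OC)(c1ccccc1)c1ccccc1
F0 | step 12 | none | none
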